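## The problem

The target 23 is a monocyclic secoiridoid aglycone. Its core is a 3,4-dihydro-2H-pyran, numbered here O1, C2 to C6. The C5=C6 enol ether is conjugated to a methyl ester on C5. C2 carries a methyl group, C3 a formyl group, and C4 an acetic acid arm esterified with hydroxytyrosol (17). There is no ring fusion, so the whole task is three contiguous stereocentres (2S,3S,4S): methyl and formyl cis, the C4 arm trans to both.

The C2/C3 pair has to be set in absolute terms. Once it sits on a ring with both substituents on one face, it can send an incoming C4 substituent to the other face.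

Three features forbid rough treatment:
- The C3 aldehyde has an α-hydrogen and, in the β-position, O1 as a vinylogous carboxylate leaving group. Base therefore threatens both epimerisation and ring opening.
- The catechol is oxidised by the reagents that make aldehydes.
- The saturated side-chain ester exchanges in acidic or basic alcohol much faster than the vinylogous C5 ester.

Aldehyde and free catechol must therefore appear last, under non-basic conditions. The hydroxytyrosyl ester must be installed after any alcoholysis step.

The enabling feature is C2. It bears O1, a methyl group and a hydrogen and is bonded to C3, so it is an acetaldehyde (6) carbon. The chain O1–C2–C3–C4–C5–(ester carbon) can be closed as a six-membered lactone, with O1 parked on the future ester carbon. That lactone is the oxidised form of the cycloadduct of acetaldehyde and a 1-alkoxydiene.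

## Retrosynthesis

**End game (23 ⇐ 22 ⇐ 21 ⇐ 20).** No skeletal bond is cut. Target 23 is traced to its bis-silyl ether 22, to the primary alcohol 21 and to the benzyl ether 20. The alternative order, oxidising C3 before the side-chain ester is in place, would pass through a hydroxy acid poised to lactonise. A hydrogenolysable catechol protection would fall together with the benzyl ether before the oxidation. The forward steps must spare the C5=C6 bond on hydrogenolysis, oxidise without base, and desilylate in a weakly acidic medium.

**Side-chain ester (20 ⇐ 16 + 19).** The acyl–oxygen bond of the side-chain ester is cut, giving acid 16 and the bis-silylated alcohol 19. Carrying the hydroxytyrosyl ester through from the conjugate addition would save steps. It would, however, expose a primary alkyl ester and two aryl silyl ethers to the acidic methanol of the ring switch, where exchange of that ester cannot be safely outrun by opening of a hindered lactone. Late esterification removes this doubt and lets a cheap nucleophile be used in excess earlier.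

**Ring switch (16 ⇐ 15 ⇐ 13).** Acid 16 comes from dimethyl ester 15 by hydrolysis of the saturated ester only. In 15 the O1–C6 bond is cut and O1 is reconnected to the ester carbon on C5. This gives δ-lactone 13, with C6 present as a dimethyl acetal on the lactone α-carbon. The cut turns a vinylogous carbonate into a plain lactone, a ring on which C4 can be made by conjugate addition and whose O1–C2–C3 segment is a cycloaddition retron. In the forward direction both esters are methyl esters, so exchange is degenerate.

**Two bonds from the enelactone (13 ⇐ 9 + 10 + 11).** The C4–CH2 bond of the arm and the C5–C6 bond are cut together. Addition of ketene silyl acetal 10 to enelactone 9 creates the enol silane exactly at C5, and orthoformate 11 then delivers C6 there. A separate formylation would have to choose between two enolisable esters; this sequence does not. The forward reaction must add anti to the C3 arm.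

**Key cut (9 ⇐ 7 ⇐ 5 + 6).** Lactone 9 is the oxidation product of cyclic acetal 7. In 7 the C2–C3 bond and the O1–acetal carbon bond are cut, giving diene 5 and acetaldehyde 6. An aldol construction of C2–C3 would need an auxiliary, a separate Z-olefination and a lactonisation. The cycloaddition makes the ring and both lasting stereocentres catalytically from achiral partners.

**Diene (5 ⇐ 3 + 4; 3 ⇐ 1).** The central single bond of the diene is cut, giving iodoalkene 3 and boronate 4; 3 comes from alkyne 1. An ylide-based enol ether synthesis would give both geometries at the enol ether, and only the E isomer can cycloadd. Cross-coupling transfers two defined geometries. The ethoxy group of 4 replaces a methoxy group without consequence, since this oxygen substituent is lost in step 4.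

**Alcohol fragment (19 ⇐ 18 ⇐ 17).** Only silicon–oxygen bonds are cut: full silylation of 17, then selective release of the alkyl silyl ether.

## Roads not taken

**Alternative 1:** The cut is C5–C6. The precursor is the formate A2, in which C4 carries two identical methoxycarbonylmethyl arms and O1 carries the formyl carbon. Enolisation of one arm, formyl transfer and dehydration would give the acetal diester A1.
- Merits: C4 becomes a stereocentre only on ring closure. The C3 aldehyde is already at the right oxidation level, masked as an acetal, so no late oxidation is needed and the catechol never meets an oxidant. In this respect it is better than the chosen plan.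
- Weak points: the two arms are equally acidic, and the choice between them rests on one neighbouring centre in an open chain. Formates are readily cleaved by base instead of acylating carbon. The C2/C3 pair must still be made separately.
- Comparison: A1 meets the chosen route at the stage of 15 and needs the same ester differentiation. Against the better oxidation-state economy, the chosen plan sets catalyst control of C2/C3 and ring control of C4.

**Alternative 2:** The cuts are O1–C2 and C3–C4. Crotonaldehyde A4, as an iminium ion of a chiral secondary amine, would take up the enol oxygen of dienol diester A5 and then close by enamine Michael addition. The product A3 is the same compound as 22.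
- Merits: it is by far the shortest road. Ring, three stereocentres and complete side chain come in one step, where the chosen route needs eleven linear steps to reach 22.
- Weak points: the enol oxygen of A5 is a weak, reversible donor, and A5 can close to a 2-pyranone with loss of its alcohol. The product aldehyde stays in contact with the amine, so enamine formation can scramble C3 and retro-oxa-Michael reaction can reopen the ring. The required cis C2/C3 arrangement has no evident kinetic or thermodynamic preference.
- Comparison: against the brevity, the chosen plan sets irreversible, separately controlled formation of each stereocentre, with C3 held at the alcohol level until the penultimate step.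

**Alternative 3:** The cut is C4–C5. The vinyl bromide A7, made from a chiral-pool C2/C3 unit, would give a C5 vinyl radical under tin hydride chain conditions. This closes 6-exo onto the enoate to give A6.
- Merits: neutral radical conditions carry the complete hydroxytyrosyl ester, so the two steps the chosen plan spends on ester exchange (steps 7 and 10) are not needed. C2/C3 need no catalyst.
- Weak points: C4 is set in a flexible 6-exo transition state of a very reactive σ-radical. Direct reduction and hydrogen transfer compete. A7 requires O-vinylation of a hindered secondary alcohol and a regiodefined bromination. The end game must free one alkyl silyl ether beside two aryl silyl ethers and then oxidise, as in the chosen plan.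
- Comparison: equal in the end game and better in carrying the ester; weaker in control of C4 and in the number of steps before the key step.

Key step: step 3

Remark on the chemistry: the ligand antipode is the one that exposes the Re face of a bound aliphatic aldehyde, assumed to be the (1R,2S)-aminoindanol series; the mirror-image ligand would be used if the sense proved opposite.

## Route

**Step 1**
Reactants: 1 benzyl prop-2-yn-1-yl ether
Product: 3 benzyl (2E)-3-iodoprop-2-en-1-yl ether, via alkenylzirconocene chloride 2 (not isolated)
Conditions: Cp2Zr(H)Cl (1.2 equiv), THF, rt, dark; then I2 (1.2 equiv), THF, 0 °C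
Reagents that add atoms: iodine, II
Why: Hydrozirconation adds Zr–H syn to the terminal alkyne with the metal at the unhindered terminus, and iodinolysis of the C–Zr bond proceeds with retention, so the E-iodoalkene should form as one isomer.

**Step 2**
Reactants: 3 benzyl (2E)-3-iodoprop-2-en-1-yl ether; 4 2-[(E)-2-ethoxyethenyl]-4,4,5,5-tetramethyl-1,3,2-dioxaborolane
Product: 5 benzyl (2E,4E)-5-ethoxypenta-2,4-dien-1-yl ether
Conditions: Pd(PPh3)4 (5 mol %), K3PO4 (3 equiv), THF/H2O, 50 °C; chromatography on Et3N-deactivated silica
Reagents that add atoms: none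
Why: Suzuki–Miyaura coupling of an alkenyl iodide with an alkenylboronate retains the geometry of both partners, so both double bonds are fixed as E; the basic medium protects the acid-labile dienyl ether.

**Step 3**
Reactants: 5 benzyl (2E,4E)-5-ethoxypenta-2,4-dien-1-yl ether; 6 acetaldehyde
Product: 7 (2S,3R,6S)-3-[(benzyloxy)methyl]-6-ethoxy-2-methyl-3,6-dihydro-2H-pyran (all-cis)
Conditions: (L)CrCl (5 mol %; L = dianion of (1R,2S)-1-{[3-(1-adamantyl)-2-hydroxy-5-methylbenzylidene]amino}indan-2-ol; trivalent chromium), powdered 4 Å molecular sieves, 6 (5 equiv), t-BuOMe, sealed vessel, 0 °C → rt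
Reagents that add atoms: none
Why: The chromium centre binds the carbonyl oxygen of 6, and the s-cis diene adds in a concerted, asynchronous [4+2] cycloaddition; the closest known reaction type is the oxa-Diels–Alder reaction of 1-alkoxydienes with aliphatic aldehydes under tridentate Schiff-base chromium chloride catalysis. The alkoxy donor puts the largest coefficient on the remote diene terminus, so that carbon bonds to the carbonyl carbon (C2–C3) and the carbonyl oxygen ends on the alkoxy-bearing carbon, which fixes the regiochemistry. The six-membered ring is closed by the cycloaddition itself, both new bonds forming on one face of the diene. The absolute configuration at C2 is set by the ligand, which leaves the Re face of the bound aldehyde open. The cis relation of the C2 methyl and the C3 benzyloxymethyl group follows from the E geometry of the diene double bond next to the benzyloxymethyl group together with the endo placement of the aldehyde substituent that this catalyst class enforces. The acetal centre is formed cis as well, from the E enol ether, but it is erased in step 4. The step needs regio-, endo- and enantioselectivity: the donor group secures the first, and the catalyst acting on a geometrically pure E,E-diene secures the other two.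

**Step 4**
Reactants: 7 (2S,3R,6S)-3-[(benzyloxy)methyl]-6-ethoxy-2-methyl-3,6-dihydro-2H-pyran
Product: 9 (5R,6S)-5-[(benzyloxy)methyl]-6-methyl-5,6-dihydro-2H-pyran-2-one, via lactol 8 (not isolated)
Conditions: CrO3, H2SO4, H2O (Jones reagent), acetone, 0 °C
Reagents that add atoms: water, O
Why: Aqueous acid hydrolyses the allylic acetal to the lactol, which hexavalent chromium oxidises at once to the unsaturated δ-lactone (Jones oxidation of a 2-alkoxy-dihydropyran); the temporary acetal centre disappears and C2 and C3 are not touched.

**Step 5**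
Reactants: 9 (5R,6S)-5-[(benzyloxy)methyl]-6-methyl-5,6-dihydro-2H-pyran-2-one; 10 tert-butyl[(1-methoxyethenyl)oxy]dimethylsilane; 11 trimethyl orthoformate
Product: 13 methyl 2-[(4S,5R,6S)-5-[(benzyloxy)methyl]-3-(dimethoxymethyl)-6-methyl-2-oxooxan-4-yl]acetate (both epimers at the lactone α-carbon), via lactone silyl ketene acetal 12 (not isolated)
Conditions: 10 (1.5 equiv), TBSOTf (10 mol %), CH2Cl2, −78 °C; then 11 (4 equiv), TBSOTf (20 mol %), −78 → −40 °C; Et3N quench
Reagents that add atoms: none
Why: Mukaiyama–Michael addition: the silyl-activated lactone is attacked axially at C4 on the face opposite the cis C3 arm and C2 methyl group, which sets C4 trans to C3. Silyl transfer leaves the enol silane only at the lactone α-carbon, which is then alkylated by the dimethoxycarbenium ion from 11 (silyl-triflate-catalysed orthoester condensation). The new α-centre is of no consequence because it becomes sp2 in step 6.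

**Step 6**
Reactants: 13 methyl 2-[(4S,5R,6S)-5-[(benzyloxy)methyl]-3-(dimethoxymethyl)-6-methyl-2-oxooxan-4-yl]acetate
Product: 15 methyl (2S,3R,4S)-3-[(benzyloxy)methyl]-4-(2-methoxy-2-oxoethyl)-2-methyl-3,4-dihydro-2H-pyran-5-carboxylate, via 2-methoxyoxane diester 14 (not isolated)
Conditions: HCl (1.25 M in MeOH), 0 → 45 °C; evaporate; PPTS (0.2 equiv), toluene, 90 °C
Reagents that add atoms: methanol, CO
Why: Acyl-lactone rearrangement of the Korte type: acid methanolysis opens the lactone to the methyl ester, and the freed C2 hydroxyl is trapped by the oxocarbenium ion of the neighbouring acetal in a six-membered ring. Acid-catalysed loss of methanol from 14 then gives the conjugated enol ether; ester exchange is degenerate and C2 to C4 cannot enolise.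

**Step 7**
Reactants: 15 methyl (2S,3R,4S)-3-[(benzyloxy)methyl]-4-(2-methoxy-2-oxoethyl)-2-methyl-3,4-dihydro-2H-pyran-5-carboxylate
Product: 16 2-[(2S,3R,4S)-3-[(benzyloxy)methyl]-5-(methoxycarbonyl)-2-methyl-3,4-dihydro-2H-pyran-4-yl]acetic acid
Conditions: LiOH·H2O (1.3 equiv), THF/H2O, 0 °C; then 1 M HCl to pH 3
Reagents that add atoms: lithium hydroxide, [Li+].[OH-]
Why: Saponification distinguishes the two methyl esters, because the C5 ester is a vinylogous carbonate deactivated by O1 while the saturated ester reacts normally; no aldehyde is present yet, so mild base is tolerated.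

**Step 8**
Reactants: 17 hydroxytyrosol, 4-(2-hydroxyethyl)benzene-1,2-diol
Product: 18 tert-butyl{2-[3,4-bis(tert-butyldimethylsilyloxy)phenyl]ethoxy}dimethylsilane
Conditions: TBSCl (3.6 equiv), imidazole, DMF, rt
Reagents that add atoms: tert-butyldimethylsilyl chloride, CC(C)(C)[Si](C)(C)Cl
Why: Imidazole-promoted silylation of all three hydroxyl groups is a standard protection and avoids any selectivity question at this stage.

**Step 9**
Reactants: 18 tert-butyl{2-[3,4-bis(tert-butyldimethylsilyloxy)phenyl]ethoxy}dimethylsilane
Product: 19 2-[3,4-bis(tert-butyldimethylsilyloxy)phenyl]ethanol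
Conditions: camphorsulfonic acid (10 mol %), MeOH/CH2Cl2, 0 °C
Reagents that add atoms: none
Why: Acid-catalysed solvolysis removes the primary alkyl silyl ether much faster than the aryl silyl ethers, whose oxygen is less basic.

**Step 10**
Reactants: 16 2-[(2S,3R,4S)-3-[(benzyloxy)methyl]-5-(methoxycarbonyl)-2-methyl-3,4-dihydro-2H-pyran-4-yl]acetic acid; 19 2-[3,4-bis(tert-butyldimethylsilyloxy)phenyl]ethanol
Product: 20 methyl (2S,3R,4S)-3-[(benzyloxy)methyl]-4-(2-{2-[3,4-bis(tert-butyldimethylsilyloxy)phenyl]ethoxy}-2-oxoethyl)-2-methyl-3,4-dihydro-2H-pyran-5-carboxylate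
Conditions: EDC·HCl (1.5 equiv), DMAP (0.2 equiv), CH2Cl2, 0 °C → rt
Reagents that add atoms: none
Why: Steglich esterification of an unhindered acid with a primary alcohol; no stereocentre is α to the activated carboxyl, so nothing can epimerise.

**Step 11**
Reactants: 20 methyl (2S,3R,4S)-3-[(benzyloxy)methyl]-4-(2-{2-[3,4-bis(tert-butyldimethylsilyloxy)phenyl]ethoxy}-2-oxoethyl)-2-methyl-3,4-dihydro-2H-pyran-5-carboxylate
Product: 21 methyl (2S,3R,4S)-4-(2-{2-[3,4-bis(tert-butyldimethylsilyloxy)phenyl]ethoxy}-2-oxoethyl)-3-(hydroxymethyl)-2-methyl-3,4-dihydro-2H-pyran-5-carboxylate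
Conditions: H2 (1 atm), Pd/C (10 wt %), EtOAc, rt; used at once
Reagents that add atoms: none
Why: Hydrogenolysis of the alkyl benzyl ether. The trisubstituted push–pull C5=C6 bond is a poor hydrogenation substrate, the homobenzylic ester is not cleaved, and neutral conditions with immediate use limit attack of the new hydroxyl on the side-chain ester.

**Step 12**
Reactants: 21 methyl (2S,3R,4S)-4-(2-{2-[3,4-bis(tert-butyldimethylsilyloxy)phenyl]ethoxy}-2-oxoethyl)-3-(hydroxymethyl)-2-methyl-3,4-dihydro-2H-pyran-5-carboxylate
Product: 22 methyl (2S,3S,4S)-4-(2-{2-[3,4-bis(tert-butyldimethylsilyloxy)phenyl]ethoxy}-2-oxoethyl)-3-formyl-2-methyl-3,4-dihydro-2H-pyran-5-carboxylate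
Conditions: Dess–Martin periodinane (1.3 equiv), CH2Cl2, 0 °C → rt
Reagents that add atoms: none
Why: Dess–Martin oxidation runs without base, so enolisation at C3 and β-elimination of O1 are avoided; the silylated catechol is inert to the oxidant.

**Step 13**
Reactants: 22 methyl (2S,3S,4S)-4-(2-{2-[3,4-bis(tert-butyldimethylsilyloxy)phenyl]ethoxy}-2-oxoethyl)-3-formyl-2-methyl-3,4-dihydro-2H-pyran-5-carboxylate
Product: 23 methyl (2S,3S,4S)-4-{2-[2-(3,4-dihydroxyphenyl)ethoxy]-2-oxoethyl}-3-formyl-2-methyl-3,4-dihydro-2H-pyran-5-carboxylate
Conditions: HF·pyridine, THF/pyridine, 0 °C → rt; pH 5 buffer work-up under argon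
Reagents that add atoms: none
Why: Fluoride cleaves the aryl silyl ethers in a weakly acidic medium, which should leave the base-sensitive β-alkoxy aldehyde and both esters intact.

## Compound list

1 | benzyl prop-2-yn-1-yl ether | C#CCOCc1ccccc1 | starting material
2 | chlorobis(cyclopentadienyl)[(1E)-3-(benzyloxy)prop-1-en-1-yl]zirconium | Cl[Zr](/C=C/COCc1ccccc1)(C1C=CC=C1)C1C=CC=C1 | intermediate
3 | benzyl (2E)-3-iodoprop-2-en-1-yl ether | I/C=C/COCc1ccccc1 | intermediate
4 | 2-[(E)-2-ethoxyethenyl]-4,4,5,5-tetramethyl-1,3,2-dioxaborolane | CCO/C=C/B1OC(C)(C)C(C)(C)O1 | starting material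
5 | benzyl (2E,4E)-5-ethoxypenta-2,4-dien-1-yl ether | CCO/C=C/C=C/COCc1ccccc1 | intermediate
6 | acetaldehyde | CC=O | starting material
7 | (2S,3R,6S)-3-[(benzyloxy)methyl]-6-ethoxy-2-methyl-3,6-dihydro-2H-pyran (all-cis) | CCO[C@H]1O[C@@H](C)[C@@H](COCc2ccccc2)C=C1 | intermediate
8 | (5R,6S)-5-[(benzyloxy)methyl]-6-methyl-5,6-dihydro-2H-pyran-2-ol (both anomers) | OC1O[C@@H](C)[C@@H](COCc2ccccc2)C=C1 | intermediate
9 | (5R,6S)-5-[(benzyloxy)methyl]-6-methyl-5,6-dihydro-2H-pyran-2-one | O=C1O[C@@H](C)[C@@H](COCc2ccccc2)C=C1 | intermediate
10 | tert-butyl[(1-methoxyethenyl)oxy]dimethylsilane | C=C(OC)O[Si](C)(C)C(C)(C)C | starting material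
11 | trimethyl orthoformate | COC(OC)OC | starting material
12 | methyl 2-[(2S,3R,4S)-3-[(benzyloxy)methyl]-6-[(tert-butyldimethylsilyl)oxy]-2-methyl-3,4-dihydro-2H-pyran-4-yl]acetate | CC(C)(C)[Si](C)(C)OC1=C[C@@H](CC(=O)OC)[C@H](COCc2ccccc2)[C@H](C)O1 | intermediate
13 | methyl 2-[(4S,5R,6S)-5-[(benzyloxy)methyl]-3-(dimethoxymethyl)-6-methyl-2-oxooxan-4-yl]acetate (both epimers at C3 of the oxanone) | O=C1O[C@@H](C)[C@@H](COCc2ccccc2)[C@H](CC(=O)OC)C1C(OC)OC | intermediate
14 | methyl (4S,5R,6S)-5-[(benzyloxy)methyl]-2-methoxy-4-(2-methoxy-2-oxoethyl)-6-methyloxane-3-carboxylate (isomers at C2 and C3 of the oxane) | COC(=O)C1C(OC)O[C@@H](C)[C@@H](COCc2ccccc2)[C@@H]1CC(=O)OC | intermediate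
15 | methyl (2S,3R,4S)-3-[(benzyloxy)methyl]-4-(2-methoxy-2-oxoethyl)-2-methyl-3,4-dihydro-2H-pyran-5-carboxylate | COC(=O)C1=CO[C@@H](C)[C@@H](COCc2ccccc2)[C@@H]1CC(=O)OC | intermediate
16 | 2-[(2S,3R,4S)-3-[(benzyloxy)methyl]-5-(methoxycarbonyl)-2-methyl-3,4-dihydro-2H-pyran-4-yl]acetic acid | COC(=O)C1=CO[C@@H](C)[C@@H](COCc2ccccc2)[C@@H]1CC(=O)O | intermediate
17 | hydroxytyrosol, 4-(2-hydroxyethyl)benzene-1,2-diol | OCCc1ccc(O)c(O)c1 | starting material
18 | tert-butyl{2-[3,4-bis(tert-butyldimethylsilyloxy)phenyl]ethoxy}dimethylsilane | CC(C)(C)[Si](C)(C)OCCc1ccc(O[Si](C)(C)C(C)(C)C)c(O[Si](C)(C)C(C)(C)C)c1 | intermediate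
19 | 2-[3,4-bis(tert-butyldimethylsilyloxy)phenyl]ethanol | OCCc1ccc(O[Si](C)(C)C(C)(C)C)c(O[Si](C)(C)C(C)(C)C)c1 | intermediate
20 | methyl (2S,3R,4S)-3-[(benzyloxy)methyl]-4-(2-{2-[3,4-bis(tert-butyldimethylsilyloxy)phenyl]ethoxy}-2-oxoethyl)-2-methyl-3,4-dihydro-2H-pyran-5-carboxylate | COC(=O)C1=CO[C@@H](C)[C@@H](COCc2ccccc2)[C@@H]1CC(=O)OCCc1ccc(O[Si](C)(C)C(C)(C)C)c(O[Si](C)(C)C(C)(C)C)c1 | intermediate
21 | methyl (2S,3R,4S)-4-(2-{2-[3,4-bis(tert-butyldimethylsilyloxy)phenyl]ethoxy}-2-oxoethyl)-3-(hydroxymethyl)-2-methyl-3,4-dihydro-2H-pyran-5-carboxylate | COC(=O)C1=CO[C@@H](C)[C@@H](CO)[C@@H]1CC(=O)OCCc1ccc(O[Si](C)(C)C(C)(C)C)c(O[Si](C)(C)C(C)(C)C)c1 | intermediate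
22 | methyl (2S,3S,4S)-4-(2-{2-[3,4-bis(tert-butyldimethylsilyloxy)phenyl]ethoxy}-2-oxoethyl)-3-formyl-2-methyl-3,4-dihydro-2H-pyran-5-carboxylate | COC(=O)C1=CO[C@@H](C)[C@@H](C=O)[C@@H]1CC(=O)OCCc1ccc(O[Si](C)(C)C(C)(C)C)c(O[Si](C)(C)C(C)(C)C)c1 | intermediate
23 | methyl (2S,3S,4S)-4-{2-[2-(3,4-dihydroxyphenyl)ethoxy]-2-oxoethyl}-3-formyl-2-methyl-3,4-dihydro-2H-pyran-5-carboxylate | COC(=O)C1=CO[C@@H](C)[C@@H](C=O)[C@@H]1CC(=O)OCCc1ccc(O)c(O)c1 | target

## Step count and least certain steps

Total: 13 steps. Longest linear sequence: 11 steps (steps 1 to 7 and 10 to 13); steps 8 and 9 prepare the alcohol fragment.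

**Step 3 (key step).** The diene has only one donor and a substituted terminus, so cycloaddition may be slow. Acetaldehyde can then be lost by evaporation or self-condensation before it reacts, and a sluggish reaction can erode the endo preference. The fallback keeps the cycloaddition but changes the dienophile and builds the methyl group by deoxygenation. It sets out from 5, which is combined under the same chromium catalysis with (tert-butyldimethylsilyloxy)acetaldehyde, a non-volatile and well-behaved partner for this catalyst class. This gives the silyloxymethyl cycloadduct F1. Fluoride frees the primary alcohol F2, tosyl chloride in pyridine gives the tosylate F3, and LiEt3BH displaces the tosylate by hydride. The sequence returns to the route at 7.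

**Step 5.** The enol silane 12 may be protonated or desilylated before it meets the carbenium ion, which would leave a lactone with two enolisable esters. Facial control in the addition could also be incomplete with so small a nucleophile. The fallback removes the second enolisable ester. It sets out from 9. Copper-mediated conjugate addition of vinylmagnesium bromide (CuBr·SMe2, TMSCl) gives the trans vinyl lactone F4. Formylation with LDA and ethyl formate can now occur only at the lactone and gives the hydroxymethylene lactone F5. The conditions of step 6 convert it to the vinyl dihydropyran F6. Hydroboration with 9-BBN and oxidative work-up give the primary alcohol F7, and TEMPO/PhI(OAc)2 oxidation in wet acetonitrile gives the acid. The sequence returns at 16.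

**Step 6.** Loss of methanol from 14 is reversible, and the sequence may stop at the saturated acetal or partition between it and 15. The fallback replaces acid-catalysed elimination by dehydration of a hemiacetal. It sets out from 14, which is isolated and hydrolysed with dilute aqueous acid to the lactol F8. Methanesulfonyl chloride and triethylamine then eliminate across the α-hydrogen of the ester. The sequence returns at 15.

**Step 11.** The palladium catalyst may saturate the C5=C6 bond during a slow debenzylation, and the liberated hydroxyl may acylate itself on the side-chain ester and expel 19. The fallback cleaves the benzyl ether by Lewis acid instead of hydrogen. It sets out from 20, which is treated with BCl3 and pentamethylbenzene in CH2Cl2 at −78 °C, and returns at 21. It makes no new compound (F0).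

**Step 13.** Even weakly basic fluoride may trigger elimination of O1 across C3–C2 or epimerise C3, and the free catechol may oxidise in air during work-up. The fallback masks the aldehyde while the silyl groups are removed. It sets out from 22, which is converted with trimethyl orthoformate and PPTS in methanol into the dimethyl acetal F9. Acetic-acid-buffered Bu4NF then gives the catechol acetal F10, and brief treatment with aqueous acetic acid releases the aldehyde. The sequence returns at 23.

## Further compounds

F1 | step 3 | (2R,3R,6S)-3-[(benzyloxy)methyl]-2-[(tert-butyldimethylsilyloxy)methyl]-6-ethoxy-3,6-dihydro-2H-pyran | CCO[C@H]1O[C@@H](CO[Si](C)(C)C(C)(C)C)[C@@H](COCc2ccccc2)C=C1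
F2 | step 3 | [(2R,3R,6S)-3-[(benzyloxy)methyl]-6-ethoxy-3,6-dihydro-2H-pyran-2-yl]methanol | CCO[C@H]1O[C@@H](CO)[C@@H](COCc2ccccc2)C=C1
F3 | step 3 | [(2R,3R,6S)-3-[(benzyloxy)methyl]-6-ethoxy-3,6-dihydro-2H-pyran-2-yl]methyl 4-methylbenzenesulfonate | CCO[C@H]1O[C@@H](COS(=O)(=O)c2ccc(C)cc2)[C@@H](COCc2ccccc2)C=C1
F4 | step 5 | (4S,5R,6S)-5-[(benzyloxy)methyl]-4-ethenyl-6-methyloxan-2-one | O=C1O[C@@H](C)[C@@H](COCc2ccccc2)[C@H](C=C)C1
F5 | step 5 | (4S,5R,6S)-5-[(benzyloxy)methyl]-4-ethenyl-3-(hydroxymethylidene)-6-methyloxan-2-one | O=C1O[C@@H](C)[C@@H](COCc2ccccc2)[C@H](C=C)C1=CO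
F6 | step 5 | methyl (2S,3R,4S)-3-[(benzyloxy)methyl]-4-ethenyl-2-methyl-3,4-dihydro-2H-pyran-5-carboxylate | COC(=O)C1=CO[C@@H](C)[C@@H](COCc2ccccc2)[C@@H]1C=C
F7 | step 5 | methyl (2S,3R,4S)-3-[(benzyloxy)methyl]-4-(2-hydroxyethyl)-2-methyl-3,4-dihydro-2H-pyran-5-carboxylate | COC(=O)C1=CO[C@@H](C)[C@@H](COCc2ccccc2)[C@@H]1CCO
F8 | step 6 | methyl (4S,5R,6S)-5-[(benzyloxy)methyl]-2-hydroxy-4-(2-methoxy-2-oxoethyl)-6-methyloxane-3-carboxylate | COC(=O)C1C(O)O[C@@H](C)[C@@H](COCc2ccccc2)[C@@H]1CC(=O)OC
F0 | step 11 | none | none
F9 | step 13 | methyl (2S,3S,4S)-4-(2-{2-[3,4-bis(tert-butyldimethylsilyloxy)phenyl]ethoxy}-2-oxoethyl)-3-(dimethoxymethyl)-2-methyl-3,4-dihydro-2H-pyran-5-carboxylate | COC(=O)C1=CO[C@@H](C)[C@@H](C(OC)OC)[C@@H]1CC(=O)OCCc1ccc(O[Si](C)(C)C(C)(C)C)c(O[Si](C)(C)C(C)(C)C)c1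
F10 | step 13 | methyl (2S,3S,4S)-4-{2-[2-(3,4-dihydroxyphenyl)ethoxy]-2-oxoethyl}-3-(dimethoxymethyl)-2-methyl-3,4-dihydro-2H-pyran-5-carboxylate | COC(=O)C1=CO[C@@H](C)[C@@H](C(OC)OC)[C@@H]1CC(=O)OCCc1ccc(O)c(O)c1
A1 | alternative 1 | methyl (2S,3S,4S)-3-(dimethoxymethyl)-4-(2-methoxy-2-oxoethyl)-2-methyl-3,4-dihydro-2H-pyran-5-carboxylate | COC(=O)C1=CO[C@@H](C)[C@@H](C(OC)OC)[C@@H]1CC(=O)OC
A2 | alternative 1 | dimethyl 3-[(2S,3S)-3-(formyloxy)-1,1-dimethoxybutan-2-yl]pentanedioate | C[C@H](OC=O)[C@@H](C(OC)OC)C(CC(=O)OC)CC(=O)OC
A3 | alternative 2 | methyl (2S,3S,4S)-4-(2-{2-[3,4-bis(tert-butyldimethylsilyloxy)phenyl]ethoxy}-2-oxoethyl)-3-formyl-2-methyl-3,4-dihydro-2H-pyran-5-carboxylate | COC(=O)C1=CO[C@@H](C)[C@@H](C=O)[C@@H]1CC(=O)OCCc1ccc(O[Si](C)(C)C(C)(C)C)c(O[Si](C)(C)C(C)(C)C)c1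
A4 | alternative 2 | crotonaldehyde, (E)-but-2-enal | C/C=C/C=O
A5 | alternative 2 | 1-{2-[3,4-bis(tert-butyldimethylsilyloxy)phenyl]ethyl} 5-methyl (2E)-4-(hydroxymethylidene)pent-2-enedioate | COC(=O)C(=CO)/C=C/C(=O)OCCc1ccc(O[Si](C)(C)C(C)(C)C)c(O[Si](C)(C)C(C)(C)C)c1
A6 | alternative 3 | methyl (2S,3R,4S)-4-(2-{2-[3,4-bis(tert-butyldimethylsilyloxy)phenyl]ethoxy}-2-oxoethyl)-3-[(tert-butyldimethylsilyloxy)methyl]-2-methyl-3,4-dihydro-2H-pyran-5-carboxylate | COC(=O)C1=CO[C@@H](C)[C@@H](CO[Si](C)(C)C(C)(C)C)[C@@H]1CC(=O)OCCc1ccc(O[Si](C)(C)C(C)(C)C)c(O[Si](C)(C)C(C)(C)C)c1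
A7 | alternative 3 | 2-[3,4-bis(tert-butyldimethylsilyloxy)phenyl]ethyl (2E,4R,5S)-5-[(2-bromo-3-methoxy-3-oxoprop-1-en-1-yl)oxy]-4-[(tert-butyldimethylsilyloxy)methyl]hex-2-enoate | COC(=O)C(Br)=CO[C@@H](C)[C@@H](CO[Si](C)(C)C(C)(C)C)/C=C/C(=O)OCCc1ccc(O[Si](C)(C)C(C)(C)C)c(O[Si](C)(C)C(C)(C)C)c1
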